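Locants are those of the decalin core of the target: C1 (ArCH2, Me), C2 (Me), C3, C4, C4a (Me), C5 (propanoic acid chain), C6 (=CMe2), C7, C8, C8a (H); ring A = C4a-C5-C6-C7-C8-C8a, ring B = C1-C2-C3-C4-C4a-C8a; β = face of the C4a methyl.
Retrosynthesis: quinone ⇐ hydroquinone dimethyl ether; C6=CMe2 ⇐ C6 ketone; C5 chain ⇐ methyl acrylate; ring A cut at C5–C6 (acylation of a sulfonyl carbanion); ArCH2 ⇐ CHO + ArMgBr; ring B cut at C2–C3 and C1–C8a.
Enabling feature: in ring B the vicinal pair C1 (quaternary)/C2 carries exactly the substituents of (E)-2-methylbut-2-enal and is flanked 1,4 by C8a and C3, which is the retron of a Diels–Alder reaction once C4 bears a temporary oxygen (C4=C4a silyl enol ether).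
Helpers: the C4 silyloxy group fixes the regiochemistry and leaves a regiospecific enol ether for making C4a quaternary (removed by Wolff–Kishner); the formyl group activates the dienophile and becomes the benzylic CH2; a phenylsulfonyl group at C5 closes ring A and is removed reductively.
Forward order: acyclic diene → ring B (cycloaddition) → C4a quaternary centre → aryl group → ring A (C5–C6) → C5 chain → isopropylidene → quinone.
Stereochemistry: C1/C2 (absolute from the catalyst, cis from the E dienophile) and C8a (exo transition state) in the key step; C4a by substrate control anti to the C8a chain and the C1 methyl; C5 by equilibration next to the C6 ketone.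

Key step: step 3

Remarks: Ar = 2,5-dimethoxy-3-methylphenyl. Names of monocyclic intermediates use their own ring numbering; the Why lines use the target locants. Assumption: the (S)-configured oxazaborolidinium catalyst is taken to give the enantiomer drawn; if the sense of induction is the opposite, its (R)-enantiomer is used.

Step 1
Reactants: 1 methyl 4-oxobutanoate; 2 diethyl (3-oxobutan-2-yl)phosphonate
Product: 3 methyl (4E)-5-methyl-6-oxohept-4-enoate
Conditions: LiCl, iPr2NEt, MeCN, 23 °C
Reagents that add atoms: none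
Why: Horner–Wadsworth–Emmons olefination of the α-methyl β-ketophosphonate under mild amine/LiCl conditions, which spare the enolisable aldehyde and the ester, should give the (E)-trisubstituted enone.

Step 2
Reactants: 3 methyl (4E)-5-methyl-6-oxohept-4-enoate
Product: 4 methyl (4E)-6-(tert-butyldimethylsilyloxy)-5-methylhepta-4,6-dienoate
Conditions: TBSOTf, Et3N, CH2Cl2, 0 °C
Reagents that add atoms: tert-butyldimethylsilyl trifluoromethanesulfonate, CC(C)(C)[Si](C)(C)OS(=O)(=O)C(F)(F)F
Why: Soft enolisation (O-silylation, then deprotonation of the acetyl methyl group) is the standard formation of a silyl dienol ether from a methyl enone and gives the cross-conjugated 2-silyloxy-1,3-diene with the E side chain untouched.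

Step 3
Reactants: 4 methyl (4E)-6-(tert-butyldimethylsilyloxy)-5-methylhepta-4,6-dienoate; 5 (2E)-2-methylbut-2-enal (tiglic aldehyde)
Product: 6 methyl 3-[3-(tert-butyldimethylsilyloxy)-6-formyl-2,5,6-trimethylcyclohex-2-en-1-yl]propanoate (exo adduct; 5-Me, 6-Me and the C1 chain mutually cis; CHO cis to H-1)
Conditions: oxazaborolidinium triflimide made from (S)-α,α-diphenylprolinol, o-tolylboroxine and HN(SO2CF3)2 (20 mol %), CH2Cl2, −78 → −40 °C
Reagents that add atoms: none
Why: The oxazaborolidinium ion binds the formyl group of 5 and lowers its LUMO, and diene 4 adds in a concerted but asynchronous [4π+2π] cycloaddition in which its CH2 terminus (largest HOMO coefficient, future C3) bonds to the enal β-carbon (future C2) slightly ahead of bond formation between the substituted terminus (future C8a) and the α-carbon (future C1); the closest known reaction type is the chiral-Lewis-acid-catalysed Diels–Alder reaction of α-substituted enals with 2-silyloxy-1,3-dienes. Ring B is the only ring closed and it closes in the [4+2] mode, leaving the C4=C4a silyl enol ether as a regiospecific handle. The cis relation of the C1 and C2 methyl groups follows from the E geometry of 5 and suprafacial addition, the C8a configuration relative to C1 from the exo transition state (formyl exo, α-methyl endo), and the absolute configuration from the catalyst, which shields one face of the bound enal. The step needs "para" regiochemistry, which the silyloxy group at C4 secures; exo selectivity, which should be favoured because the catalyst-bound formyl group avoids the endo quadrant crowded by the C4a methyl group and the terminal side chain while the small α-methyl group tolerates it; and π-facial selectivity, which is the task of the catalyst.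

Step 4
Reactants: 6 methyl 3-[3-(tert-butyldimethylsilyloxy)-6-formyl-2,5,6-trimethylcyclohex-2-en-1-yl]propanoate
Product: 7 methyl 3-[2-formyl-2,3,6-trimethyl-5-oxo-6-(phenylsulfanylmethyl)cyclohexyl]propanoate (2-Me, 3-Me, 6-Me and the C1 chain on one face; CHO and CH2SPh on the other)
Conditions: PhSCH2Cl, ZnBr2 (20 mol %), CH2Cl2, 0 → 23 °C
Reagents that add atoms: chloromethyl phenyl sulfide, ClCSc1ccccc1
Why: Lewis-acid-mediated α-(phenylsulfanyl)methylation of a silyl enol ether (SN1 alkylation by a thionium ion) attacks the future C4a regiospecifically and should enter from the α face, anti to the adjacent C8a side chain and to the 1,3-related C1 methyl group, so that the C4a methyl ends cis to the C1 and C2 methyls; the non-enolisable aldehyde is a spectator.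

Step 5
Reactants: 8 4-methoxy-2-methylphenol
Product: 9 2-bromo-4-methoxy-6-methylphenol
Conditions: NBS, MeCN, 0 °C
Reagents that add atoms: N-bromosuccinimide, O=C1CCC(=O)N1Br
Why: Electrophilic aromatic bromination is directed ortho to the free hydroxyl group, whose para position is blocked by the methoxy group.

Step 6
Reactants: 9 2-bromo-4-methoxy-6-methylphenol
Product: 10 1-bromo-2,5-dimethoxy-3-methylbenzene
Conditions: MeI, K2CO3, acetone, 56 °C
Reagents that add atoms: iodomethane, CI
Why: Williamson O-methylation of the phenoxide gives the hydroquinone dimethyl ether that is carried to the last step.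

Step 7
Reactants: 7 methyl 3-[2-formyl-2,3,6-trimethyl-5-oxo-6-(phenylsulfanylmethyl)cyclohexyl]propanoate; 10 1-bromo-2,5-dimethoxy-3-methylbenzene
Product: 12 methyl 3-[2-[Ar(hydroxy)methyl]-2,3,6-trimethyl-5-oxo-6-(phenylsulfanylmethyl)cyclohexyl]propanoate (carbinol epimers), via arylmagnesium bromide 11 (not isolated)
Conditions: 10, Mg, THF, 50 °C; then 7, THF, −78 → −20 °C; aq NH4Cl
Reagents that add atoms: none
Why: Grignard formation and 1,2-addition, which at low temperature should select the aldehyde over the ketone flanked by a quaternary carbon and over the ester; the new carbinol centre is removed in the next step, so its configuration does not matter.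

Step 8
Reactants: 12 methyl 3-[2-[Ar(hydroxy)methyl]-2,3,6-trimethyl-5-oxo-6-(phenylsulfanylmethyl)cyclohexyl]propanoate
Product: 13 methyl 3-[2-(ArCH2)-2,3,6-trimethyl-5-oxo-6-(phenylsulfanylmethyl)cyclohexyl]propanoate
Conditions: Et3SiH, CF3CO2H, CH2Cl2, 0 °C
Reagents that add atoms: none
Why: Ionic hydrogenation: the benzylic cation, stabilised by the ortho-methoxy group, should be captured by hydride from the silane faster than it can rearrange, while ketone, ester and sulfide are inert.

Step 9
Reactants: 13 methyl 3-[2-(ArCH2)-2,3,6-trimethyl-5-oxo-6-(phenylsulfanylmethyl)cyclohexyl]propanoate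
Product: 16 3-[2-(ArCH2)-2,3,6-trimethyl-6-(phenylsulfanylmethyl)cyclohexyl]propanoic acid, via keto acid 14 (not isolated), via hydrazone 15 (not isolated)
Conditions: KOH, N2H4·H2O, diethylene glycol, 130 → 200 °C; then 1 M HCl
Reagents that add atoms: potassium hydroxide, [K+].[OH-]
Why: Wolff–Kishner reduction removes the C4 carbonyl helper, which has no epimerisable neighbour (C4a is quaternary), and the same hot hydroxide saponifies the ester to the acid needed for ring closure; the sulfur is kept as the sulfide here because a sulfone could leave in a 1,3-elimination from the carbanion at C4.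

Step 10
Reactants: 16 3-[2-(ArCH2)-2,3,6-trimethyl-6-(phenylsulfanylmethyl)cyclohexyl]propanoic acid
Product: 17 3-[6-(benzenesulfonylmethyl)-2-(ArCH2)-2,3,6-trimethylcyclohexyl]propanoic acid
Conditions: H2O2 (30 %), Na2WO4 (cat.), MeOH, 23 °C
Reagents that add atoms: hydrogen peroxide, OO
Why: Tungstate-catalysed oxidation of sulfide to sulfone is chemoselective in the absence of alkenes and should leave the electron-rich arene and the acid untouched.

Step 11
Reactants: 17 3-[6-(benzenesulfonylmethyl)-2-(ArCH2)-2,3,6-trimethylcyclohexyl]propanoic acid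
Product: 19 5-(benzenesulfonyl)-1-(ArCH2)-1,2,4a-trimethyl-trans-decalin-6-one (target locants; C5 unassigned), via acyl imidazolide 18 (not isolated)
Conditions: CDI, THF, 23 °C; then LiN(iPr)2 (3 equiv), THF, −78 → 0 °C; aq NH4Cl
Reagents that add atoms: none
Why: Intramolecular C-acylation of the α-sulfonyl carbanion by the acyl imidazolide (Claisen-type condensation) closes ring A at C5–C6 as a six-membered ring and is driven by deprotonation of the acidic β-keto sulfone; the trans ring fusion is already fixed by the trans arrangement of the two reacting arms at C4a and C8a.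

Step 12
Reactants: 19 5-(benzenesulfonyl)-1-(ArCH2)-1,2,4a-trimethyl-trans-decalin-6-one; 20 methyl acrylate
Product: 21 methyl 3-[5-(benzenesulfonyl)-1-(ArCH2)-1,2,4a-trimethyl-6-oxo-trans-decalin-5-yl]propanoate (C5 unassigned)
Conditions: DBU (0.2 equiv), MeCN, 23 → 50 °C
Reagents that add atoms: none
Why: Michael addition of the stabilised β-keto sulfone anion to the unhindered acrylate is regiospecific for C5, the only acidic site, and should occur anti to the axial C4a methyl; the configuration of this temporary quaternary centre does not matter.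

Step 13
Reactants: 21 methyl 3-[5-(benzenesulfonyl)-1-(ArCH2)-1,2,4a-trimethyl-6-oxo-trans-decalin-5-yl]propanoate
Product: 23 methyl 3-[1-(ArCH2)-1,2,4a-trimethyl-6-oxo-trans-decalin-5-yl]propanoate (C5 chain β and equatorial), via C5 epimer 22 (not isolated)
Conditions: aluminium amalgam, THF/H2O, 23 °C; then NaOMe (cat.), MeOH, 23 °C
Reagents that add atoms: none
Why: Reductive desulfonylation of the β-keto sulfone gives the ketone through its enolate, and base equilibration of the enolisable C5 centre should place the side chain equatorial (β, cis to the C4a methyl) on the rigid trans-decalin chair, which is the configuration of the target.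

Step 14
Reactants: 23 methyl 3-[1-(ArCH2)-1,2,4a-trimethyl-6-oxo-trans-decalin-5-yl]propanoate
Product: 24 methyl 3-[1-(ArCH2)-1,2,4a-trimethyl-6-(propan-2-ylidene)-trans-decalin-5-yl]propanoate
Conditions: TiCl4, Zn, pyridine, THF, 66 °C; 23 and acetone (10 equiv) added slowly
Reagents that add atoms: acetone, CC(C)=O
Why: McMurry cross-coupling with excess acetone (reductive carbonyl olefination by low-valent titanium) builds the tetrasubstituted exocyclic alkene directly from the hindered ketone under non-basic conditions, so that C5 should not epimerise, and the ester reacts much more slowly than the two ketones.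

Step 15
Reactants: 24 methyl 3-[1-(ArCH2)-1,2,4a-trimethyl-6-(propan-2-ylidene)-trans-decalin-5-yl]propanoate
Product: 25 3-[1-(ArCH2)-1,2,4a-trimethyl-6-(propan-2-ylidene)-trans-decalin-5-yl]propanoic acid
Conditions: LiOH, THF/MeOH/H2O, 23 °C; then 1 M HCl to pH 4, 0 °C
Reagents that add atoms: lithium hydroxide, [Li+].[OH-]
Why: Saponification of the unhindered methyl ester; the tetrasubstituted alkene is inert to base, and the cold, brief acidification should avoid its migration.

Step 16
Reactants: 25 3-[1-(ArCH2)-1,2,4a-trimethyl-6-(propan-2-ylidene)-trans-decalin-5-yl]propanoic acid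
Product: 26 target
Conditions: (NH4)2Ce(NO3)6, MeCN/H2O, 0 °C
Reagents that add atoms: water, O
Why: Oxidative demethylation of the para-dimethoxyarene by ceric ammonium nitrate gives the 1,4-benzoquinone (carbonyl oxygens from water) within minutes at 0 °C, conditions the acid and the tetrasubstituted alkene should survive.

Compound list
1 | methyl 4-oxobutanoate | COC(=O)CCC=O | starting material
2 | diethyl (3-oxobutan-2-yl)phosphonate | CCOP(=O)(OCC)C(C)C(C)=O | starting material
3 | methyl (4E)-5-methyl-6-oxohept-4-enoate | COC(=O)CC/C=C(\C)C(C)=O | intermediate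
4 | methyl (4E)-6-(tert-butyldimethylsilyloxy)-5-methylhepta-4,6-dienoate | COC(=O)CC/C=C(\C)C(=C)O[Si](C)(C)C(C)(C)C | intermediate
5 | (2E)-2-methylbut-2-enal (tiglic aldehyde) | C/C=C(\C)C=O | starting material
6 | methyl 3-[3-(tert-butyldimethylsilyloxy)-6-formyl-2,5,6-trimethylcyclohex-2-en-1-yl]propanoate, exo adduct (5-Me, 6-Me and C1 chain cis; CHO cis to H-1) | O=C[C@]1(C)[C@@H](CCC(=O)OC)C(C)=C(O[Si](C)(C)C(C)(C)C)C[C@H]1C | intermediate
7 | methyl 3-[2-formyl-2,3,6-trimethyl-5-oxo-6-(phenylsulfanylmethyl)cyclohexyl]propanoate (2-Me, 3-Me, 6-Me and C1 chain on one face; CHO and CH2SPh on the other) | O=C[C@]1(C)[C@@H](CCC(=O)OC)[C@](C)(CSc2ccccc2)C(=O)C[C@H]1C | intermediate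
8 | 4-methoxy-2-methylphenol | COc1ccc(O)c(C)c1 | starting material
9 | 2-bromo-4-methoxy-6-methylphenol | COc1cc(C)c(O)c(Br)c1 | intermediate
10 | 1-bromo-2,5-dimethoxy-3-methylbenzene | COc1cc(C)c(OC)c(Br)c1 | intermediate
11 | (2,5-dimethoxy-3-methylphenyl)magnesium bromide | COc1cc(C)c(OC)c([Mg]Br)c1 | intermediate (not isolated)
12 | methyl 3-[2-[Ar(hydroxy)methyl]-2,3,6-trimethyl-5-oxo-6-(phenylsulfanylmethyl)cyclohexyl]propanoate, carbinol epimers | COc1cc(C)c(OC)c(c1)C(O)[C@]2(C)[C@@H](CCC(=O)OC)[C@](C)(CSc3ccccc3)C(=O)C[C@H]2C | intermediate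
13 | methyl 3-[2-(ArCH2)-2,3,6-trimethyl-5-oxo-6-(phenylsulfanylmethyl)cyclohexyl]propanoate | COc1cc(C)c(OC)c(c1)C[C@]2(C)[C@@H](CCC(=O)OC)[C@](C)(CSc3ccccc3)C(=O)C[C@H]2C | intermediate
14 | 3-[2-(ArCH2)-2,3,6-trimethyl-5-oxo-6-(phenylsulfanylmethyl)cyclohexyl]propanoic acid | COc1cc(C)c(OC)c(c1)C[C@]2(C)[C@@H](CCC(=O)O)[C@](C)(CSc3ccccc3)C(=O)C[C@H]2C | intermediate (not isolated)
15 | hydrazone of 14 at the ring ketone | COc1cc(C)c(OC)c(c1)C[C@]2(C)[C@@H](CCC(=O)O)[C@](C)(CSc3ccccc3)C(=NN)C[C@H]2C | intermediate (not isolated)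
16 | 3-[2-(ArCH2)-2,3,6-trimethyl-6-(phenylsulfanylmethyl)cyclohexyl]propanoic acid | COc1cc(C)c(OC)c(c1)C[C@]2(C)[C@@H](CCC(=O)O)[C@](C)(CSc3ccccc3)CC[C@H]2C | intermediate
17 | 3-[6-(benzenesulfonylmethyl)-2-(ArCH2)-2,3,6-trimethylcyclohexyl]propanoic acid | COc1cc(C)c(OC)c(c1)C[C@]2(C)[C@@H](CCC(=O)O)[C@](C)(CS(=O)(=O)c3ccccc3)CC[C@H]2C | intermediate
18 | N-acyl imidazole of 17 | COc1cc(C)c(OC)c(c1)C[C@]2(C)[C@@H](CCC(=O)n3ccnc3)[C@](C)(CS(=O)(=O)c4ccccc4)CC[C@H]2C | intermediate (not isolated)
19 | 5-(benzenesulfonyl)-1-(ArCH2)-1,2,4a-trimethyl-trans-decalin-6-one (target locants; 1-Me, 2-Me, 4a-Me β; H-8a α; C5 unassigned) | COc1cc(C)c(OC)c(c1)C[C@]2(C)[C@H]3CCC(=O)C(S(=O)(=O)c4ccccc4)[C@]3(C)CC[C@H]2C | intermediate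
20 | methyl acrylate | C=CC(=O)OC | starting material
21 | methyl 3-[5-(benzenesulfonyl)-1-(ArCH2)-1,2,4a-trimethyl-6-oxo-trans-decalin-5-yl]propanoate (C5 unassigned) | COc1cc(C)c(OC)c(c1)C[C@]2(C)[C@H]3CCC(=O)C(CCC(=O)OC)(S(=O)(=O)c4ccccc4)[C@]3(C)CC[C@H]2C | intermediate
22 | methyl 3-[1-(ArCH2)-1,2,4a-trimethyl-6-oxo-trans-decalin-5-yl]propanoate, C5 chain α (axial) | COc1cc(C)c(OC)c(c1)C[C@]2(C)[C@H]3CCC(=O)[C@H](CCC(=O)OC)[C@]3(C)CC[C@H]2C | intermediate (not isolated)
23 | methyl 3-[1-(ArCH2)-1,2,4a-trimethyl-6-oxo-trans-decalin-5-yl]propanoate, C5 chain β (equatorial) | COc1cc(C)c(OC)c(c1)C[C@]2(C)[C@H]3CCC(=O)[C@@H](CCC(=O)OC)[C@]3(C)CC[C@H]2C | intermediate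
24 | methyl 3-[1-(ArCH2)-1,2,4a-trimethyl-6-(propan-2-ylidene)-trans-decalin-5-yl]propanoate | COc1cc(C)c(OC)c(c1)C[C@]2(C)[C@H]3CCC(=C(C)C)[C@@H](CCC(=O)OC)[C@]3(C)CC[C@H]2C | intermediate
25 | 3-[1-(ArCH2)-1,2,4a-trimethyl-6-(propan-2-ylidene)-trans-decalin-5-yl]propanoic acid | COc1cc(C)c(OC)c(c1)C[C@]2(C)[C@H]3CCC(=C(C)C)[C@@H](CCC(=O)O)[C@]3(C)CC[C@H]2C | intermediate
26 | target | CC1=CC(=O)C=C(C[C@]2(C)[C@H]3CCC(=C(C)C)[C@@H](CCC(=O)O)[C@]3(C)CC[C@H]2C)C1=O | target

Total step count: 16. Longest linear sequence: 14 steps (steps 1–4 and 7–16, from methyl 4-oxobutanoate).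

Steps most likely to fail

Step 3. The cycloaddition may lose exo control (a formyl-endo transition state inverts C8a relative to C1), or the enol ether may add 1,2 to the aldehyde instead of cycloadding. The fallback keeps the cycloaddition only for the C1/C2 pair and resets C8a by hydrogen delivery. It sets out from 6 (any C8a ratio): Saegusa–Ito oxidation (Pd(OAc)2, MeCN, 23 °C) erases C8a and gives the enone methyl 3-(6-formyl-2,5,6-trimethyl-3-oxocyclohex-1-en-1-yl)propanoate F1. Hydrogenation (H2, palladium on carbon, EtOAc) should deliver hydrogen to the face opposite the two methyl groups at C1 and C2, giving the ketone methyl 3-(2-formyl-2,3,6-trimethyl-5-oxocyclohexyl)propanoate F2 with H-8a cis to the formyl group. Thermodynamic silyl enol ether formation (TBSCl, NaI, Et3N, MeCN, 70 °C) then returns to the route at 6.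

Step 12. The conjugate addition may stall or revert because C5 becomes quaternary next to the quaternary C4a. The fallback makes the C5–CH2 bond before ring A exists and forms the crowded centre intramolecularly. It sets out from 17: the dianion (LiN(iPr)2, 2 equiv, THF, −78 °C; the carboxylate protects its own α-position) adds through the primary α-sulfonyl carbanion to methyl acrylate and gives 3-[6-[1-(benzenesulfonyl)-4-methoxy-4-oxobutyl]-2-(ArCH2)-2,3,6-trimethylcyclohexyl]propanoic acid F3. Activation with CDI gives its N-acyl imidazole F4 (not isolated), which KN(SiMe3)2 (THF, −78 → 0 °C) should close onto the tertiary sulfonyl carbanion, returning to the route at 21.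

Step 14. The olefination may suffer from pinacol formation or homocoupling, from attack of low-valent titanium on the ester, and from low conversion at the hindered C6 carbonyl. The fallback builds the isopropylidene group by 1,2-addition and allylic reduction. It sets out from 23: CH2=C(CH3)MgBr with CeCl3 (THF, −78 → 0 °C) adds to C6, and the tertiary alkoxide closes onto the ester to give the allylic δ-lactone of 3-[1-(ArCH2)-6-hydroxy-1,2,4a-trimethyl-6-(prop-1-en-2-yl)-trans-decalin-5-yl]propanoic acid F5. Pd(PPh3)4 (cat.) with NaBH4 in THF ionises the tertiary allylic C–O bond, and hydride attack at the CH2 terminus of the π-allyl complex should give the tetrasubstituted alkene and the free acid. This returns to the route at 25, so step 15 is not needed.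

Further compounds
F1 | step 3 | methyl 3-(6-formyl-2,5,6-trimethyl-3-oxocyclohex-1-en-1-yl)propanoate | O=C[C@]1(C)C(CCC(=O)OC)=C(C)C(=O)C[C@H]1C
F2 | step 3 | methyl 3-(2-formyl-2,3,6-trimethyl-5-oxocyclohexyl)propanoate (H-1 cis to CHO; C6 epimers) | O=C[C@]1(C)[C@@H](CCC(=O)OC)C(C)C(=O)C[C@H]1C
F3 | step 12 | 3-[6-[1-(benzenesulfonyl)-4-methoxy-4-oxobutyl]-2-(ArCH2)-2,3,6-trimethylcyclohexyl]propanoic acid | COc1cc(C)c(OC)c(c1)C[C@]2(C)[C@@H](CCC(=O)O)[C@](C)(C(CCC(=O)OC)S(=O)(=O)c3ccccc3)CC[C@H]2C
F4 | step 12 | N-acyl imidazole of F3 (not isolated) | COc1cc(C)c(OC)c(c1)C[C@]2(C)[C@@H](CCC(=O)n3ccnc3)[C@](C)(C(CCC(=O)OC)S(=O)(=O)c4ccccc4)CC[C@H]2C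
F5 | step 14 | δ-lactone of 3-[1-(ArCH2)-6-hydroxy-1,2,4a-trimethyl-6-(prop-1-en-2-yl)-trans-decalin-5-yl]propanoic acid (C6 unassigned) | COc1cc(C)c(OC)c(c1)C[C@]2(C)[C@H]3CCC4(C(C)=C)OC(=O)CC[C@H]4[C@]3(C)CC[C@H]2C
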